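**Retrosynthetic overview**
1. Target ⇒ (acetylation, N–O cleavage, allylic oxidation at C3′, desilylation, Wittig methylenation at C2) ⇒ a protected octalone in which ring A is held as the enone C2=O / C1=C8a.
2. Ring A of that octalone is cut at C1=C8a (aldol condensation) and C3–C4 (Michael addition): a ring-B ketone (C8a=O), a CH2=NMe2+ unit (C4) and ethyl acetoacetate (C3, C2, C1) are joined in one flask. This works because in ring A the methylidene-bearing C2 and the ring-fusion alkene carbon C8a are 1,5 to each other (C2–C3–C4–C4a–C8a), a 1,5-diketone retron once C2 carries oxygen, and because C4a and C8 both flank C8a and can equilibrate.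
3. Ring-B ketone ⇐ allyl β-keto ester: C8–C1′ by iminium-catalysed Michael addition to crotonaldehyde, C2′–O by enamine α-oxyamination, C3′–C4′ by Grignard addition; the allyl ester is then removed with zerovalent palladium.
4. β-Keto ester ⇐ cis-6-silyloxy-5-methylcyclohexanone ⇐ racemic ketal ketone by hydrogenation with dynamic kinetic resolution (sets C5 and C6).
5. Ring order: ring B comes with the starting material; ring A is formed last, in the key step.

Key step: step 10

Numbering and abbreviations: target numbering is used for all intermediates. Ring A: C1 (=CH), C2 (C=CH2), C3, C4. Ring fusion: C4a (sp3), C8a (sp2). Ring B: C5 (CH–CH3), C6 (CH–O), C7, C8 (CH–side chain). Side chain: C1′ (CH–CH3), C2′ (CH–O), C3′ (C=O), C4′, C5′. TBS = tert-butyldimethylsilyl; TMPO = (2,2,6,6-tetramethylpiperidin-1-yl)oxy; binap = 2,2′-bis(diphenylphosphanyl)-1,1′-binaphthyl; dpen = 1,2-diphenylethane-1,2-diamine.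

Assumption: racemic ketone 1 and Grignard reagent 12 are taken as purchasable. Two temporary stereocentres are formed without control (the quaternary C8 in 9–16, the carbinol C3′ in 13–29), are carried as epimer mixtures, and are written without a descriptor. The catalyst antipodes in steps 1, 5 and 6 are chosen from the usual shielding models and would be inverted if the sense proved opposite.

**Route**

Step 1
Reactants: 1 rac-7-methyl-1,4-dioxaspiro[4.5]decan-8-one
Product: 2 (7S,8R)-7-methyl-1,4-dioxaspiro[4.5]decan-8-ol (cis; C5 S and C6 R in target numbering)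
Conditions: H2 (8 atm), RuCl2[(S)-binap][(R,R)-dpen] (0.5 mol %), t-BuOK (10 mol %), i-PrOH, 25 °C
Reagents that add atoms: none
Why: Bifunctional RuCl2(diphosphine)(diamine) ketone hydrogenation run as a dynamic kinetic resolution: t-BuOK racemises the α-methyl centre through the enolate faster than reduction and the chiral catalyst hydrogenates one ketone enantiomer from the equatorial side, so C5 (S) and C6 (R) should be set together as the cis alcohol.

Step 2
Reactants: 2 (7S,8R)-7-methyl-1,4-dioxaspiro[4.5]decan-8-ol; 3 tert-butyl(chloro)dimethylsilane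
Product: 4 tert-butyl(dimethyl){[(7S,8R)-7-methyl-1,4-dioxaspiro[4.5]decan-8-yl]oxy}silane
Conditions: 3, imidazole, DMF, 25 °C
Reagents that add atoms: tert-butyl(chloro)dimethylsilane, CC(C)(C)[Si](C)(C)Cl
Why: Imidazole-mediated silylation of a secondary alcohol protects the C6 oxygen for the basic steps that follow.

Step 3
Reactants: 4 tert-butyl(dimethyl){[(7S,8R)-7-methyl-1,4-dioxaspiro[4.5]decan-8-yl]oxy}silane
Product: 5 (3S,4R)-4-(TBS-oxy)-3-methylcyclohexan-1-one
Conditions: pyridinium p-toluenesulfonate (cat.), acetone/H2O, 50 °C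
Reagents that add atoms: water, O
Why: Mild acid-catalysed acetal hydrolysis frees the C8a ketone while the secondary silyl ether should survive the weakly acidic pyridinium salt.

Step 4
Reactants: 5 (3S,4R)-4-(TBS-oxy)-3-methylcyclohexan-1-one; 6 diallyl carbonate
Product: 7 allyl (4S,5R)-5-(TBS-oxy)-4-methyl-2-oxocyclohexane-1-carboxylate (keto/enol mixture; C1 epimers)
Conditions: NaH (2.5 equiv), 6, THF, reflux; aq. HCl work-up
Reagents that add atoms: diallyl carbonate, C=CCOC(=O)OCC=C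
Why: Claisen-type C-acylation of the ketone under thermodynamic control places the ester at the less hindered α-carbon C8, remote from the C5 methyl group, and turns C8 into a soft carbon acid for step 5.

Step 5
Reactants: 7 allyl (4S,5R)-5-(TBS-oxy)-4-methyl-2-oxocyclohexane-1-carboxylate; 8 (E)-but-2-enal
Product: 9 allyl (4S,5R)-5-(TBS-oxy)-4-methyl-2-oxo-1-[(2R)-4-oxobutan-2-yl]cyclohexane-1-carboxylate (epimers at the quaternary carbon)
Conditions: 8 (2 equiv), (S)-2-{bis[3,5-bis(trifluoromethyl)phenyl][(trimethylsilyl)oxy]methyl}pyrrolidine (10 mol %), PhCO2H (10 mol %), toluene, 0 °C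
Reagents that add atoms: (E)-but-2-enal, C/C=C/C=O
Why: Iminium-ion organocatalysis (Michael addition of a β-keto ester to an enal): the diarylsilyloxymethyl group of the (S)-pyrrolidine shields one face of the E-iminium ion of crotonaldehyde, so the enol of 7 adds to the open face of the β-carbon and sets C1′ with the target configuration, while the quaternary C8 is only a temporary centre.

Step 6
Reactants: 9 allyl (4S,5R)-5-(TBS-oxy)-4-methyl-2-oxo-1-[(2R)-4-oxobutan-2-yl]cyclohexane-1-carboxylate; 10 2,2,6,6-tetramethylpiperidin-1-oxyl (TEMPO)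
Product: 11 allyl (4S,5R)-5-(TBS-oxy)-4-methyl-2-oxo-1-[(2S,3R)-4-oxo-3-(TMPO)butan-2-yl]cyclohexane-1-carboxylate
Conditions: 10, CuCl2·2H2O (10 mol %), (5R)-5-benzyl-2,2,3-trimethylimidazolidin-4-one trifluoroacetate (20 mol %), acetone, air, 0 °C
Reagents that add atoms: TEMPO, CC1(C)CCCC(C)(C)N1[O]
Why: Enamine organocatalysis with copper-mediated TEMPO transfer (α-oxyamination of an aldehyde): the benzyl group of the imidazolidinone shields one face of the E-enamine, so oxygen should be delivered to the other face and set C2′ (R) under catalyst control, and the alkoxyamine formed is a base-stable protected alcohol.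

Step 7
Reactants: 11 allyl (4S,5R)-5-(TBS-oxy)-4-methyl-2-oxo-1-[(2S,3R)-4-oxo-3-(TMPO)butan-2-yl]cyclohexane-1-carboxylate; 12 (2-methylprop-1-en-1-yl)magnesium bromide
Product: 13 allyl (4S,5R)-5-(TBS-oxy)-1-[(2S,3R)-4-hydroxy-6-methyl-3-(TMPO)hept-5-en-2-yl]-4-methyl-2-oxocyclohexane-1-carboxylate (C3′ epimers)
Conditions: 12 (1.3 equiv), THF, −78 °C; AcOH quench at −78 °C
Reagents that add atoms: (2-methylprop-1-en-1-yl)magnesium bromide, CC(C)=C[Mg]Br
Why: Grignard addition to the aldehyde, which at −78 °C is far more electrophilic than the hindered ketone next to the quaternary carbon and than the allyl ester; the new carbinol centre C3′ is not controlled and is erased by oxidation in step 13.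

Step 8
Reactants: 13 allyl (4S,5R)-5-(TBS-oxy)-1-[(2S,3R)-4-hydroxy-6-methyl-3-(TMPO)hept-5-en-2-yl]-4-methyl-2-oxocyclohexane-1-carboxylate; 14 tert-butyldimethylsilyl trifluoromethanesulfonate
Product: 15 allyl (4S,5R)-5-(TBS-oxy)-1-[(2S,3R)-4-(TBS-oxy)-6-methyl-3-(TMPO)hept-5-en-2-yl]-4-methyl-2-oxocyclohexane-1-carboxylate
Conditions: 14, 2,6-lutidine, CH2Cl2, −78 → 0 °C
Reagents that add atoms: tert-butyldimethylsilyl trifluoromethanesulfonate, CC(C)(C)[Si](C)(C)OS(=O)(=O)C(F)(F)F
Why: Silyl triflate silylation of the hindered secondary allylic alcohol blocks lactonisation onto the allyl ester and masks the C3′ oxygen for the basic steps.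

Step 9
Reactants: 15 allyl (4S,5R)-5-(TBS-oxy)-1-[(2S,3R)-4-(TBS-oxy)-6-methyl-3-(TMPO)hept-5-en-2-yl]-4-methyl-2-oxocyclohexane-1-carboxylate
Product: 17 (2S,4R,5S)-4-(TBS-oxy)-2-[(2S,3R)-4-(TBS-oxy)-6-methyl-3-(TMPO)hept-5-en-2-yl]-5-methylcyclohexan-1-one, via keto acid 16 (not isolated)
Conditions: Pd(PPh3)4 (5 mol %), morpholine, THF, 25 → 40 °C
Reagents that add atoms: none
Why: Tsuji–Trost deallylation (π-allyl palladium, morpholine as allyl acceptor) gives the β-keto acid 16, which loses CO2 spontaneously; C8 should be protonated mainly to the equatorial epimer (trans to the axial C6 silyl ether) and remains correctable in step 10.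

Step 10
Reactants: 17 (2S,4R,5S)-4-(TBS-oxy)-2-[(2S,3R)-4-(TBS-oxy)-6-methyl-3-(TMPO)hept-5-en-2-yl]-5-methylcyclohexan-1-one; 18 dimethyl(methylidene)ammonium iodide; 19 ethyl 3-oxobutanoate
Product: 26 (4aS,5S,6R,8S)-6-(TBS-oxy)-8-[(2S,3R)-4-(TBS-oxy)-6-methyl-3-(TMPO)hept-5-en-2-yl]-5-methyl-4,4a,5,6,7,8-hexahydronaphthalen-2(3H)-one, via lithium enolate 20 (not isolated), via Mannich base 21 (not isolated), via methylene ketone 22 (not isolated), via Michael adduct 23 (not isolated), via keto ester 24 (not isolated), via keto acid 25 (not isolated)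
Conditions: LiN(i-Pr)2, THF, −78 °C; 18, −78 → 0 °C; then 19, NaOEt (0.3 equiv), EtOH, reflux; then aq. KOH, reflux; AcOH to pH 5
Reagents that add atoms: dimethyl(methylidene)ammonium iodide, C[N+](C)=C.[I-]; ethyl 3-oxobutanoate, CCOC(=O)CC(C)=O
Why: Kinetic deprotonation of 17 at C4a (the only CH2 beside the ketone) and Mannich reaction of enolate 20 with the iminium salt give the β-amino ketone 21; hot ethoxide then expels dimethylamine (E1cB) to the exo-methylene ketone 22, which is trapped at once by the acetoacetate anion in a Michael addition that forms C3–C4 (23). The methyl ketone carbon C1 of 23 then closes ring A onto the C8a carbonyl by a 6-(enolendo)-exo-trig aldol addition and dehydration (C1=C8a, 24), and saponification with loss of CO2 through keto acid 25 removes the activating ester. The closest known reaction type is the Robinson annulation in its Mannich-base variant (α-methylene ketone made in situ plus acetoacetic ester), run here as a one-flask three-component process that adds four carbons and both ring-A bonds. The new stereocentre C4a and the epimerisable C8 are α to the ketone before closure and γ to the enone afterwards, so both should equilibrate in the basic medium to the isomer in which the C4–C4a bond, the C5 methyl group and the C8 side chain are all equatorial on ring B (the axial C6 silyl ether penalises the C8 epimer by a 1,3-diaxial contact), which is the target arrangement. The step needs regioselectivity twice: aminomethylation at C4a rather than C8 is secured by kinetic enolate formation at the CH2 instead of the hindered CH, and fused rather than bridged aldol closure is secured because the bridged ketol cannot dehydrate and reverts, whereas the fused ketol drains into the conjugated enone.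

Step 11
Reactants: 26 (4aS,5S,6R,8S)-6-(TBS-oxy)-8-[(2S,3R)-4-(TBS-oxy)-6-methyl-3-(TMPO)hept-5-en-2-yl]-5-methyl-4,4a,5,6,7,8-hexahydronaphthalen-2(3H)-one; 27 methyltriphenylphosphonium bromide
Product: 28 (4aS,5S,6R,8S)-6-(TBS-oxy)-8-[(2S,3R)-4-(TBS-oxy)-6-methyl-3-(TMPO)hept-5-en-2-yl]-5-methyl-2-methylidene-2,3,4,4a,5,6,7,8-octahydronaphthalene
Conditions: 27, t-BuOK, THF, 0 → 25 °C
Reagents that add atoms: methyltriphenylphosphonium bromide, C[P+](c1ccccc1)(c1ccccc1)c1ccccc1.[Br-]
Why: Wittig methylenation of the enone carbonyl with the non-stabilised ylide proceeds by 1,2-addition and converts C2=O into the exocyclic C2=CH2 of the diene without touching the silyl ethers or the alkoxyamine.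

Step 12
Reactants: 28 (4aS,5S,6R,8S)-6-(TBS-oxy)-8-[(2S,3R)-4-(TBS-oxy)-6-methyl-3-(TMPO)hept-5-en-2-yl]-5-methyl-2-methylidene-2,3,4,4a,5,6,7,8-octahydronaphthalene
Product: 29 (4aS,5S,6R,8S)-8-[(2S,3R)-4-hydroxy-6-methyl-3-(TMPO)hept-5-en-2-yl]-5-methyl-2-methylidene-2,3,4,4a,5,6,7,8-octahydronaphthalen-6-ol (C3′ epimers)
Conditions: Bu4NF, THF, 25 → 45 °C
Reagents that add atoms: none
Why: Fluoride-induced desilylation removes both silyl groups in one operation and leaves the N–O ether and the diene untouched.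

Step 13
Reactants: 29 (4aS,5S,6R,8S)-8-[(2S,3R)-4-hydroxy-6-methyl-3-(TMPO)hept-5-en-2-yl]-5-methyl-2-methylidene-2,3,4,4a,5,6,7,8-octahydronaphthalen-6-ol
Product: 30 (2S,3R)-2-[(1S,3R,4S,4aS)-3-hydroxy-4-methyl-7-methylidene-1,2,3,4,4a,5,6,7-octahydronaphthalen-1-yl]-6-methyl-3-(TMPO)hept-5-en-4-one
Conditions: MnO2 (excess), CH2Cl2, 25 °C
Reagents that add atoms: none
Why: MnO2 oxidises only the allylic alcohol at C3′ (both C3′ epimers converge on the enone), the saturated C6 alcohol being inert to this reagent.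

Step 14
Reactants: 30 (2S,3R)-2-[(1S,3R,4S,4aS)-3-hydroxy-4-methyl-7-methylidene-1,2,3,4,4a,5,6,7-octahydronaphthalen-1-yl]-6-methyl-3-(TMPO)hept-5-en-4-one
Product: 31 (2S,3R)-3-hydroxy-2-[(1S,3R,4S,4aS)-3-hydroxy-4-methyl-7-methylidene-1,2,3,4,4a,5,6,7-octahydronaphthalen-1-yl]-6-methylhept-5-en-4-one
Conditions: Zn dust, AcOH/THF/H2O, 25 → 40 °C
Reagents that add atoms: none
Why: Dissolving-metal reduction (Zn, AcOH) cleaves the weak N–O bond of the alkoxyamine and frees the C2′ alcohol under weakly acidic conditions that should not enolise the α-oxy ketone.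

Step 15
Reactants: 31 (2S,3R)-3-hydroxy-2-[(1S,3R,4S,4aS)-3-hydroxy-4-methyl-7-methylidene-1,2,3,4,4a,5,6,7-octahydronaphthalen-1-yl]-6-methylhept-5-en-4-one; 32 acetic anhydride
Product: 33 target CNP0302999.1 (C6 and C2′ diacetate; 4aS,5S,6R,8S,1′S,2′R)
Conditions: 32, pyridine, 4-(dimethylamino)pyridine (cat.), CH2Cl2, 0 → 25 °C
Reagents that add atoms: acetic anhydride, CC(=O)OC(C)=O
Why: Nucleophile-catalysed acylation (4-(dimethylamino)pyridine) esterifies both secondary alcohols (C6 and C2′) and gives the target.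

**Compound list**
1 | rac-7-methyl-1,4-dioxaspiro[4.5]decan-8-one (racemate) | CC1CC2(CCC1=O)OCCO2 | starting material
2 | (7S,8R)-7-methyl-1,4-dioxaspiro[4.5]decan-8-ol | O1CCOC12C[C@H](C)[C@H](O)CC2 | intermediate
3 | tert-butyl(chloro)dimethylsilane | CC(C)(C)[Si](C)(C)Cl | starting material
4 | tert-butyl(dimethyl){[(7S,8R)-7-methyl-1,4-dioxaspiro[4.5]decan-8-yl]oxy}silane | O1CCOC12C[C@H](C)[C@H](O[Si](C)(C)C(C)(C)C)CC2 | intermediate
5 | (3S,4R)-4-(TBS-oxy)-3-methylcyclohexan-1-one | O=C1C[C@H](C)[C@H](O[Si](C)(C)C(C)(C)C)CC1 | intermediate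
6 | diallyl carbonate | C=CCOC(=O)OCC=C | starting material
7 | allyl (4S,5R)-5-(TBS-oxy)-4-methyl-2-oxocyclohexane-1-carboxylate (C1 epimers/enol) | O=C1C[C@H](C)[C@H](O[Si](C)(C)C(C)(C)C)CC1C(=O)OCC=C | intermediate
8 | (E)-but-2-enal | C/C=C/C=O | starting material
9 | allyl (4S,5R)-5-(TBS-oxy)-4-methyl-2-oxo-1-[(2R)-4-oxobutan-2-yl]cyclohexane-1-carboxylate (epimers at quaternary C) | O=C1C[C@H](C)[C@H](O[Si](C)(C)C(C)(C)C)CC1(C(=O)OCC=C)[C@H](C)CC=O | intermediate
10 | 2,2,6,6-tetramethylpiperidin-1-oxyl (TEMPO) | CC1(C)CCCC(C)(C)N1[O] | starting material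
11 | allyl (4S,5R)-5-(TBS-oxy)-4-methyl-2-oxo-1-[(2S,3R)-4-oxo-3-(TMPO)butan-2-yl]cyclohexane-1-carboxylate | O=C1C[C@H](C)[C@H](O[Si](C)(C)C(C)(C)C)CC1(C(=O)OCC=C)[C@H](C)[C@@H](ON2C(C)(C)CCCC2(C)C)C=O | intermediate
12 | (2-methylprop-1-en-1-yl)magnesium bromide | CC(C)=C[Mg]Br | starting material
13 | allyl (4S,5R)-5-(TBS-oxy)-1-[(2S,3R)-4-hydroxy-6-methyl-3-(TMPO)hept-5-en-2-yl]-4-methyl-2-oxocyclohexane-1-carboxylate (C3′ epimers) | O=C1C[C@H](C)[C@H](O[Si](C)(C)C(C)(C)C)CC1(C(=O)OCC=C)[C@H](C)[C@@H](ON2C(C)(C)CCCC2(C)C)C(O)C=C(C)C | intermediate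
14 | tert-butyldimethylsilyl trifluoromethanesulfonate | CC(C)(C)[Si](C)(C)OS(=O)(=O)C(F)(F)F | starting material
15 | allyl (4S,5R)-5-(TBS-oxy)-1-[(2S,3R)-4-(TBS-oxy)-6-methyl-3-(TMPO)hept-5-en-2-yl]-4-methyl-2-oxocyclohexane-1-carboxylate | O=C1C[C@H](C)[C@H](O[Si](C)(C)C(C)(C)C)CC1(C(=O)OCC=C)[C@H](C)[C@@H](ON2C(C)(C)CCCC2(C)C)C(O[Si](C)(C)C(C)(C)C)C=C(C)C | intermediate
16 | β-keto acid from 15 (free carboxylic acid at the quaternary carbon) | O=C1C[C@H](C)[C@H](O[Si](C)(C)C(C)(C)C)CC1(C(=O)O)[C@H](C)[C@@H](ON2C(C)(C)CCCC2(C)C)C(O[Si](C)(C)C(C)(C)C)C=C(C)C | intermediate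
17 | (2S,4R,5S)-4-(TBS-oxy)-2-[(2S,3R)-4-(TBS-oxy)-6-methyl-3-(TMPO)hept-5-en-2-yl]-5-methylcyclohexan-1-one | O=C1C[C@H](C)[C@H](O[Si](C)(C)C(C)(C)C)C[C@H]1[C@H](C)[C@@H](ON2C(C)(C)CCCC2(C)C)C(O[Si](C)(C)C(C)(C)C)C=C(C)C | intermediate
18 | dimethyl(methylidene)ammonium iodide | C[N+](C)=C.[I-] | starting material
19 | ethyl 3-oxobutanoate | CCOC(=O)CC(C)=O | starting material
20 | lithium enolate of 17 (C8a–OLi, C8a=C4a) | [Li]OC1=C[C@H](C)[C@H](O[Si](C)(C)C(C)(C)C)C[C@H]1[C@H](C)[C@@H](ON2C(C)(C)CCCC2(C)C)C(O[Si](C)(C)C(C)(C)C)C=C(C)C | intermediate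
21 | Mannich base: 6-[(dimethylamino)methyl] derivative of 17 (aminomethyl trans to the C5 methyl) | O=C1[C@@H](CN(C)C)[C@H](C)[C@H](O[Si](C)(C)C(C)(C)C)C[C@H]1[C@H](C)[C@@H](ON2C(C)(C)CCCC2(C)C)C(O[Si](C)(C)C(C)(C)C)C=C(C)C | intermediate
22 | exo-methylene ketone: 6-methylidene derivative of 17 | O=C1C(=C)[C@H](C)[C@H](O[Si](C)(C)C(C)(C)C)C[C@H]1[C@H](C)[C@@H](ON2C(C)(C)CCCC2(C)C)C(O[Si](C)(C)C(C)(C)C)C=C(C)C | intermediate
23 | Michael adduct: ethyl 2-acetyl-3-(2-oxocyclohexyl)propanoate built on 17 (new chain on C4a) | O=C1[C@@H](CC(C(C)=O)C(=O)OCC)[C@H](C)[C@H](O[Si](C)(C)C(C)(C)C)C[C@H]1[C@H](C)[C@@H](ON2C(C)(C)CCCC2(C)C)C(O[Si](C)(C)C(C)(C)C)C=C(C)C | intermediate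
24 | ethyl 2-oxo-octalin-3-carboxylate (3-ethoxycarbonyl derivative of 26) | O=C1C=C2[C@@H](CC1C(=O)OCC)[C@H](C)[C@H](O[Si](C)(C)C(C)(C)C)C[C@H]2[C@H](C)[C@@H](ON3C(C)(C)CCCC3(C)C)C(O[Si](C)(C)C(C)(C)C)C=C(C)C | intermediate
25 | 3-carboxylic acid of 26 | O=C1C=C2[C@@H](CC1C(=O)O)[C@H](C)[C@H](O[Si](C)(C)C(C)(C)C)C[C@H]2[C@H](C)[C@@H](ON3C(C)(C)CCCC3(C)C)C(O[Si](C)(C)C(C)(C)C)C=C(C)C | intermediate
26 | (4aS,5S,6R,8S)-6-(TBS-oxy)-8-[(2S,3R)-4-(TBS-oxy)-6-methyl-3-(TMPO)hept-5-en-2-yl]-5-methyl-4,4a,5,6,7,8-hexahydronaphthalen-2(3H)-one | O=C1C=C2[C@@H](CC1)[C@H](C)[C@H](O[Si](C)(C)C(C)(C)C)C[C@H]2[C@H](C)[C@@H](ON3C(C)(C)CCCC3(C)C)C(O[Si](C)(C)C(C)(C)C)C=C(C)C | intermediate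
27 | methyltriphenylphosphonium bromide | C[P+](c1ccccc1)(c1ccccc1)c1ccccc1.[Br-] | starting material
28 | (4aS,5S,6R,8S)-6-(TBS-oxy)-8-[(2S,3R)-4-(TBS-oxy)-6-methyl-3-(TMPO)hept-5-en-2-yl]-5-methyl-2-methylidene-2,3,4,4a,5,6,7,8-octahydronaphthalene | C=C1C=C2[C@@H](CC1)[C@H](C)[C@H](O[Si](C)(C)C(C)(C)C)C[C@H]2[C@H](C)[C@@H](ON3C(C)(C)CCCC3(C)C)C(O[Si](C)(C)C(C)(C)C)C=C(C)C | intermediate
29 | C6,C3′-diol with C2′–TMPO (C3′ epimers) | C=C1C=C2[C@@H](CC1)[C@H](C)[C@H](O)C[C@H]2[C@H](C)[C@@H](ON3C(C)(C)CCCC3(C)C)C(O)C=C(C)C | intermediate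
30 | C3′ enone with C6–OH and C2′–TMPO | C=C1C=C2[C@@H](CC1)[C@H](C)[C@H](O)C[C@H]2[C@H](C)[C@@H](ON3C(C)(C)CCCC3(C)C)C(=O)C=C(C)C | intermediate
31 | C6,C2′-dihydroxy enone | C=C1C=C2[C@@H](CC1)[C@H](C)[C@H](O)C[C@H]2[C@H](C)[C@@H](O)C(=O)C=C(C)C | intermediate
32 | acetic anhydride | CC(=O)OC(C)=O | starting material
33 | CNP0302999.1: (4aS,5S,6R,8S)-8-[(2S,3R)-3-acetoxy-6-methyl-4-oxohept-5-en-2-yl]-5-methyl-2-methylidene-2,3,4,4a,5,6,7,8-octahydronaphthalen-6-yl acetate | C=C1C=C2[C@@H](CC1)[C@H](C)[C@H](OC(C)=O)C[C@H]2[C@H](C)[C@@H](OC(C)=O)C(=O)C=C(C)C | target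

Total step count: 15. Longest linear sequence: 15 steps (1 → 33; the route is fully linear).

**Steps most likely to fail, with fallbacks**

Step 10 (key step). The amine elimination and Michael capture may be incomplete, the exo-methylene ketone may self-condense before it is trapped, bridged aldol closure may compete, and silyl ethers may be partly lost in hot alkali. The fallback sets out from 17 and comes back at 26; it closes ring A through C4–C4a and C1=C8a instead. The kinetic lithium enolate of 17 (LiN(i-Pr)2, THF, −78 °C) is added to 3-(trimethylsilyl)but-3-en-2-one to give the α-silyl 1,5-diketone F1 (α-silyl vinyl ketone variant of the Robinson annulation). NaOMe in MeOH then removes the silyl group to give the 1,5-diketone F2, which closes by aldol condensation in the same medium to 26.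

Step 6. Enamine formation beside the quaternary C8 may be slow, the enamine may lose the β-keto ester by retro-Michael fragmentation (eroding C1′), and facial control may be mismatched with the existing C1′ centre. The fallback sets out from 9 and comes back at 17; it inverts the order of ester removal and oxygenation so that the enamine chemistry runs on a substrate with a tertiary, poorly leaving carbon at C8. Decarboxylation of 9 (Pd(OAc)2, PPh3, HCO2H, Et3N, THF) gives the keto aldehyde F3. α-Oxyamination as in step 6 gives the keto aldehyde alkoxyamine F4, addition of 12 at −78 °C gives the allylic alcohol F5, and silylation with 14 and 2,6-lutidine gives 17.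

Step 1. Racemisation of the α-methyl ketone may be too slow relative to hydrogenation, giving insufficient enantiomeric purity or cis selectivity. The fallback sets out from 1 and comes back at 2; it replaces catalytic dynamic resolution by diastereoselective reduction and enzymatic resolution. Li[HB(s-Bu)3] (THF, −78 °C) attacks equatorially and gives the racemic cis alcohol F6. Candida antarctica lipase B with vinyl acetate should acetylate the (8R) enantiomer to the acetate F7, which is separated from the unreacted (7R,8S) alcohol; K2CO3 in MeOH then gives 2.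

Further compounds
F1 | step 10 | α-silyl 1,5-diketone: 17 carrying a 3-oxo-2-(trimethylsilyl)butyl group on C4a | O=C1[C@@H](CC([Si](C)(C)C)C(C)=O)[C@H](C)[C@H](O[Si](C)(C)C(C)(C)C)C[C@H]1[C@H](C)[C@@H](ON2C(C)(C)CCCC2(C)C)C(O[Si](C)(C)C(C)(C)C)C=C(C)C
F2 | step 10 | 1,5-diketone: 17 carrying a 3-oxobutyl group on C4a | O=C1[C@@H](CCC(C)=O)[C@H](C)[C@H](O[Si](C)(C)C(C)(C)C)C[C@H]1[C@H](C)[C@@H](ON2C(C)(C)CCCC2(C)C)C(O[Si](C)(C)C(C)(C)C)C=C(C)C
F3 | step 6 | keto aldehyde: (3R)-3-[(1S,4R,5S)-4-(TBS-oxy)-5-methyl-2-oxocyclohexyl]butanal | O=C1C[C@H](C)[C@H](O[Si](C)(C)C(C)(C)C)C[C@H]1[C@H](C)CC=O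
F4 | step 6 | keto aldehyde alkoxyamine: (2R,3S)-3-[(1S,4R,5S)-4-(TBS-oxy)-5-methyl-2-oxocyclohexyl]-2-(TMPO)butanal | O=C1C[C@H](C)[C@H](O[Si](C)(C)C(C)(C)C)C[C@H]1[C@H](C)[C@@H](ON2C(C)(C)CCCC2(C)C)C=O
F5 | step 6 | allylic alcohol: 17 with free C3′–OH (C3′ epimers) | O=C1C[C@H](C)[C@H](O[Si](C)(C)C(C)(C)C)C[C@H]1[C@H](C)[C@@H](ON2C(C)(C)CCCC2(C)C)C(O)C=C(C)C
F6 | step 1 | racemic cis-7-methyl-1,4-dioxaspiro[4.5]decan-8-ol (both enantiomers) | O1CCOC12C[C@H](C)[C@H](O)CC2.O1CCOC12C[C@@H](C)[C@@H](O)CC2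
F7 | step 1 | (7S,8R)-7-methyl-1,4-dioxaspiro[4.5]decan-8-yl acetate | O1CCOC12C[C@H](C)[C@H](OC(C)=O)CC2
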